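- Start from the neighbour of south charged with 0.032 M of J in place of 19 mM, and before integrating anything, ask how much catalyst each flask keeps at work. The problem is this:

| flask | E | X | G | J | time | remark |
|---|---|---|---|---|---|---|
| south-east | 1.2 M (fed, over 0.800 min) | 1.56 M | 60 mM | 19 mM | 1.0 min | all but E at the start; E goes in evenly over 0.800 min, the run ends at 1.0 min |
| west | 1.2 M | 1.56 M (fed, over 0.800 min) | 60 mM | 19 mM | 1.0 min | a stirred flask in which X is dosed at a steady rate over 0.800 min without added volume, worked up at 1.0 min |
| east | 1.2 M | 1.56 M | 60 mM | 19 mM |  | one stirred flow tank at steady state, fed with the mixture as stated, mean residence time 1.0 min |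
| south | 1.2 M | 1.56 M | 60 mM | 19 mM | 1.0 min | a closed flask charged with all of it at once and left for 1.0 min |

    X + G → X.G (k1 = 8.48 M⁻¹ s⁻¹)
    E + X.G → E.X.G (k2 = 1.45 M⁻¹ s⁻¹)
    E.X.G → G + Q (k3 = 2.79 s⁻¹)
    G + J → G.J (k4 = 3040 M⁻¹ s⁻¹)

- order of the set-ups by the amount of Q at the outlet or at the end, in percent of the E put in, highest first (south-east / west / east / south)
- amount of Q at the outlet or at the end, in percent of the E put in, south-east
- amount of Q at the outlet or at the end, in percent of the E put in, west
- amount of Q at the outlet or at the end, in percent of the E put in, east
- amount of Q at the outlet or at the end, in percent of the E put in, south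

- the stated concentrations are those of everything mixed, before any reaction; amounts are the same in each set-up
- the feed brings no volume worth counting
- run time (south-east): 1.0 min

- Follow one G in south at the first moment. Step 1 runs at 0.23 times the rate of step 4, so J takes a share of 81.3%. Applied to the 60 mM of G, that is 48.8 mM, more than the 19 mM of J.
- Doubt this, because those odds hold for the start and shift as J is used. Yet G charged exceeds J charged by 41.0 mM, and against that excess J lasts about 0.00802 s, shorter than the 0.358 s of step 3, so in this estimate J is bound before a turn is done. Count J as wholly bound, and call G charged less J charged the working catalyst, W = 41.0 mM.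
- Now suppose W waits as X.G. E then decays as a pseudo-first-order species, with k2 times W times the time equal to 3.57, which leaves 2.82% of E in south.
- Object that a turn holds other waits. At the charge, X takes 0.0756 s to find G and step 3 takes 0.358 s, beside 0.575 s for step 2. The rate is W over the sum of the waits, and integrating it subtracts 0.755 from 3.57, so 6.01% of E stays.
- Object again that [X] sinks as E turns over, towards 0.319 M. Using that floor for the whole run costs 1.27 and leaves 10.0%. Commit, then, to 90.0% to 94.0% of Q in south, and leave the fed flasks and the tank unreckoned.
- The forecast gives south > west > south-east > east, with south-east 77%, west 88%, east 74% and south 93%, on the ground that “anything that keeps E high for the whole run wins”.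
- The simulation gives south-east 76.6%, west 87.7%, east 73.7% and south 93.5%, in the order south > west > south-east > east. After 10.0 min, south holds X.G at 68.3% of the catalyst charged, and W over G charged is 68.3%. A run that parts from the forecast in south needs a setting moved: with G at 52.8 mM the answer has moved 5 points, and W is 33.8 mM, while with all amounts held the time does the same at 0.824 min or 1.43 min. In the neighbour, W is 28.0 mM; the same subtraction, scaled to the part of E used up in a first pass, gives 16.2% of E left, and that flask shows 17.5%.

The numbers of this flask are invented; the run is a simulation.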